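Abbreviations: TBS = tert-butyldimethylsilyl, TES = triethylsilyl, PMB = 4-methoxybenzyl, PMP = 4-methoxyphenyl. Carbon numbers C1–C50 are those of the target (C1 lactone carbonyl, C41 ring carbon bearing the lactone oxygen).

## Analysis of the target

Target 56 is a 42-membered macrolactone (C1 to O41) with a C42–C50 side chain, fifteen stereocentres and four Z alkenes (C2=C3, C4=C5, C20=C21, C38=C39). Read from the SMILES, the configuration is 7S,9R,11S,13R,15S,17R,18R,19S,23R,27R,31R,41S,42S,43R,49R. The six hydroxyls at C7–C17 are all 1,3-anti; C18-methyl is anti to O17 and syn to O19; C23, C27 and C31 are isolated carbinols of like sense, each three methylenes apart; C41–C43 is a syn,syn triad; C49 is remote. The sensitive groups are the (2Z,4Z)-4-methyldienoate (2Z to 2E isomerisation whenever the acyl group is activated in the presence of nucleophiles), the allylic C19 carbinol beside a trisubstituted Z alkene, and every β-oxygenated carbonyl intermediate (elimination). Twelve free hydroxyls must be told apart from O41 and released at the end under one mild regime. The difficulty is size combined with remote stereocentres that no single substrate bias can relay. The feature used here is that the C5–C19 chain, written with C5 and C19 as carboxyl carbons, has a twofold axis through C12; only the C18 methyl breaks it. The two halves of the hexol are therefore homotopic and can be built simultaneously.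

## Retrosynthetic reasoning

**Last step.** Target 56 is traced to macrolactone 55, in which eight hydroxyls are TBS ethers and O9/O11 and O13/O15 are bridged as PMP acetals. Both groups fall to aqueous HF, so one operation releases all twelve hydroxyls after the ring and the dienoate are in place.

**C1–O41.** Opening the lactone of 55 gives seco acid 53. This is the only heteroatom bond in the ring, a 42-membered ring closes without strain, and cutting here allows the dienoate to be made on an acyclic fragment. The forward reaction must activate a (2Z,4Z)-dienoic acid without eroding the C2=C3 geometry and must find only one free hydroxyl, which the TES/TBS distinction at O41 ensures (52 from 51).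

**C19–C20.** Cutting between the C19 carbinol and the alkene carbon C20 divides 50 into two halves of similar size, aldehyde 23 (C1–C19) and alkenyl iodide 49 (C20–C50). An alkenylchromium addition tolerates the dienoate ester of 23. C19 is created next to C18/C17, whose 2,3-anti arrangement makes Felkin and 1,3-anti preferences point the same way.

**C38=C39.** The isolated Z alkene of 49 is cut into phosphonium salt 36 and aldehyde 47. A non-stabilised ylide gives Z geometry reliably, and the cut falls in the unfunctionalised stretch, so both partners are simple.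

**Fragment 47 (C39–C50).** C42–C43 is cut as a syn-aldol between imide 41 and aldehyde 40, which sets two centres in one step. C40–C41 is cut as a catalytic allylation with 5 at the alcohol oxidation level, so the epimerisable α-methyl aldehyde is never isolated. Aldehyde 40 comes from epoxide 37, which supplies C49.

**Fragment 36 (C20–C38).** The three 1,5-related carbinols are traced to 24 by iteration: allylation with 5 makes one C–C bond and one carbinol, and linear hydroformylation adds the one carbon that places the next carbonyl three methylenes away (25 to 33). C20=C21 is cut as an α-iodoethylidene Wittig reaction on aldehyde 33, which fixes the Z geometry before the union.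

**C1–C5.** In 23 both alkenes are cut as Z-selective phosphonate olefinations (C4=C5 from aldehyde 18, C2=C3 from enal 21). The C3 and C19 primary alcohols of diol 20 are distinguished by allylic oxidation, so C19 needs no protecting group.

**C18-methyl and symmetry breaking.** The methyl of 16 is removed to give β-hydroxy ester 15, for which the dianion alkylation gives the required anti relation. This demands a free O17, a protected O15 and a non-enolisable C5 end; hence the prior statistical mono-reduction of one of the two homotopic esters of 13 (to 14) and selective silylation of the primary hydroxyl.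

**Differentiating O9/O15 from O7/O17.** Diol diester 13 is traced to tetraol 12 by oxidative cyclisation of each PMB ether onto its outer 1,3-hydroxyl, which uses no new protecting-group atoms. 12 comes from bis(keto ester) 11 by directed anti reduction of both ketones.

**Key disconnection: C8–C9 and C15–C16.** Both bonds of 11 are cut at once to give dialdehyde 9 and two molecules of dienolate 3. The cut is placed here because each aldehyde carries a β-PMB ether that can direct the addition 1,3-anti, and because the two aldehydes are homotopic. The forward step makes two bonds and two stereocentres in one flask and brings in C5–C8 and C16–C19 at the right oxidation levels.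

**Dialdehyde and dienolate.** 9 comes from diene 8 by cleavage of both alkenes, and 8 from diol 7 by etherification. 7 is the double allylation product of 4 with 5, so C11 and C13 are set by one catalyst. 3 comes from 1 in two silylations.

## Alternatives that were turned down

**Alternative 1:** The C3–C4 single bond between the two Z alkenes is cut, so ring closure and diene formation coincide. In the forward sense the C41 hydroxyl carries a (Z)-3-iodoacrylate and C4 a tributylstannyl alkene; Pd(PPh3)4 with copper thiophene-2-carboxylate joins the two sp2 carbons intramolecularly to give macrolide A1.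
- For: the ester bond is made intermolecularly from a three-carbon acid, the dienoate never exists as an activated acyl derivative, and the coupling is neutral and stereoretentive.
- Against: it needs a geometrically pure, α-branched trisubstituted alkenylstannane whose slow transmetallation invites protodestannylation and homocoupling at high dilution. (Z)-β-Iodoacrylates isomerise during esterification of a hindered secondary alcohol. The disconnection says nothing about the C7–C19 array; the three anti-acetonides of A1 imply a separate, linear polyol synthesis.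
- Comparison: on the integrity of C2=C3 during ring closure this alternative is stronger than the lactonisation used here. The chosen strategy offers instead four carbinol centres and two C–C bonds in two operations from bulk chemicals, and it places its riskiest step at the start, where material is cheap.

**Alternative 2:** The C20=C21 alkene is cut. A diisopropylsilylene bridge between O19 and O23 holds an isopropenyl group on C19 and an allyl group on C23, and the second-generation Hoveyda–Grubbs catalyst RuCl2(H2IMes)(=CH-C6H4-2-OiPr) closes the eight-membered silylene acetal A2.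
- For: the medium ring enforces the Z geometry, and C19 and C23 are both set before the union, so no stereocentre is formed in a fragment coupling.
- Against: two hindered secondary alcohols must be attached to one silicon in sequence, which usually costs an excess of one advanced half. Metathesis to a trisubstituted alkene through a 1,1-disubstituted olefin is slow. The ruthenium carbene forces the other alkenes to be introduced afterwards, so A2 still lacks C1–C4 and C39–C50 and a long linear endgame follows.
- Comparison: this alternative is stronger on control of the C20=C21 geometry, which here rests on a kinetic Wittig selectivity. The chosen route offers a union of fully elaborated halves with only five steps after it, and the short polyol synthesis.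

**Alternative 3:** The ring is cut at C38–C39 as an alkyne. An open-chain ester with two methyl-capped alkynes is closed by Mo(≡CC6H4-4-OMe)(OSiPh3)3 with release of a volatile small alkyne to give cycloalkyne A3, which is then semi-hydrogenated to the Z alkene.
- For: the catalyst ignores alkenes, the closure takes place in an unhindered methylene stretch far from any stereocentre, and the Z geometry follows from syn hydrogenation.
- Against: the open-chain ester must be made by acylating the hindered C41 hydroxyl with the complete (2Z,4Z)-dienoic acid, the same isomerisation hazard as lactonisation without ring closure as the reward. The semi-hydrogenation must spare a conjugated dienoate and two other alkenes at the penultimate step.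
- Comparison: as a ring closure this alternative is probably the most dependable of the three and more dependable than macrolactonisation. The chosen route offers instead a Wittig reaction on small fragments that sets C38=C39 early and leaves no late reduction, and again the two-directional polyol synthesis.

Key step: step 6

Remark on the chemistry (catalyst sense): the iridium catalyst carrying (S)-Cl,MeO-BIPHEP is taken to give the (4S,6S)-diol 7; steps 19, 22, 25 and 36 need the same spatial sense of allyl delivery and use the same ligand antipode, so if the sense were opposite the (R)-ligand would serve throughout.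

Remark on the chemistry (acetal carbons): each PMP acetal spans an anti-1,3-diol and is expected to form as a mixture of epimers at the acetal carbon, which is carried like a tetrahydropyranyl ether and lost in step 45; the SMILES leave this carbon unassigned.

## Route

Step 1
Reactants: 1 methyl acetoacetate
Product: 2 methyl 3-(trimethylsilyloxy)but-2-enoate
Conditions: Me3SiCl, Et3N, hexane, rt
Reagents that add atoms: chlorotrimethylsilane, C[Si](C)(C)Cl
Why: O-silylation of the enol form of a β-keto ester under soft enolisation; standard silyl enol ether formation.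

Step 2
Reactants: 2 methyl 3-(trimethylsilyloxy)but-2-enoate
Product: 3 1-methoxy-1,3-bis(trimethylsilyloxy)buta-1,3-diene
Conditions: LiN(iPr)2, THF, −78 °C; Me3SiCl, −78 °C → rt
Reagents that add atoms: chlorotrimethylsilane, C[Si](C)(C)Cl
Why: Kinetic γ-deprotonation of the vinylogous ester and O-silylation of the dienolate; the standard preparation of this bis(silyloxy)diene.

Step 3
Reactants: 4 propane-1,3-diol; 5 allyl acetate
Product: 7 (4S,6S)-nona-1,8-diene-4,6-diol, via (S)-hex-5-ene-1,3-diol 6 (not isolated)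
Conditions: 5 (10 equiv), [Ir(cod)Cl]2 (5 mol%), (S)-Cl,MeO-BIPHEP (10 mol%), 4-chloro-3-nitrobenzoic acid (20 mol%), Cs2CO3 (40 mol%), 1,4-dioxane, 90 °C
Reagents that add atoms: none
Why: Iridium-catalysed transfer-hydrogenative carbonyl allylation: the cyclometallated π-allyl complex dehydrogenates each primary alcohol and allylates the transient aldehyde under ligand control, setting C11 and C13. The second allylation is matched with the first, so the C2-symmetric diol should be enriched and the meso isomer a minor, separable diastereomer.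

Step 4
Reactants: 7 (4S,6S)-nona-1,8-diene-4,6-diol
Product: 8 (4S,6S)-4,6-bis(4-methoxybenzyloxy)nona-1,8-diene
Conditions: NaH, 4-methoxybenzyl chloride, Bu4NI (cat.), DMF, 0 °C → rt
Reagents that add atoms: 4-methoxybenzyl chloride, COc1ccc(CCl)cc1
Why: Williamson etherification of both alkoxides; benzyl-type ethers are chosen because a β-alkoxy group, unlike a β-silyloxy group, gives strong 1,3-anti induction in step 6.

Step 5
Reactants: 8 (4S,6S)-4,6-bis(4-methoxybenzyloxy)nona-1,8-diene
Product: 9 (3R,5R)-3,5-bis(4-methoxybenzyloxy)heptanedial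
Conditions: O3, CH2Cl2/MeOH, pyridine, −78 °C (metered to the fading of an azo-dye indicator); PPh3, −78 °C → rt; used crude
Reagents that add atoms: ozone, [O-][O+]=O
Why: Ozonolysis with reductive work-up cleaves both terminal alkenes; the indicator reacts after the alkenes and before the electron-rich arenes, and the β-alkoxy dialdehyde is used at once to avoid elimination.

Step 6
Reactants: 9 (3R,5R)-3,5-bis(4-methoxybenzyloxy)heptanedial; 3 1-methoxy-1,3-bis(trimethylsilyloxy)buta-1,3-diene
Product: 11 C5–C19 bis(5-hydroxy-3-keto ester), via mono-aldol aldehyde 10 (not isolated)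
Conditions: 3 (2.6 equiv), BF3·OEt2 (2.2 equiv), CH2Cl2, −78 °C; aq. NaHCO3, then dilute HCl/THF, 0 °C
Reagents that add atoms: none
Why: BF3 binds each aldehyde oxygen and the terminal carbon of the dienolate adds through an open, extended transition state (vinylogous Mukaiyama aldol); silicon leaves as Me3SiF and the remaining enol silyl ether is hydrolysed to the β-keto ester on work-up. The closest known reaction type is the BF3-mediated Mukaiyama aldol of bis(silyloxy)dienes with β-alkoxy aldehydes under 1,3-anti induction, run here on both ends of one molecule. No ring is closed. C9 is controlled by the C11 PMB ether and C15 by the C13 PMB ether: in the reactive conformer the β C–O dipole opposes the activated carbonyl and the nucleophile enters on the face away from the rest of the chain, which gives each new carbinol 1,3-anti to its neighbour. The step needs face selectivity at each aldehyde, secured by the non-chelating Lewis acid and the benzyl-type ethers, and γ- over α-attack of the dienolate, which is the normal course for this diene under Lewis acid activation. No end differentiation is needed because the two aldehydes are homotopic through the axis at C12, so mono-adduct 10 is the same compound whichever end reacts first. The two additions select independently, so any minor isomer is a diastereomer of 11 and can be removed.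

Step 7
Reactants: 11 C5–C19 bis(5-hydroxy-3-keto ester)
Product: 12 dimethyl (3R,5R,7S,9S,11R,13R)-3,5,11,13-tetrahydroxy-7,9-bis(4-methoxybenzyloxy)pentadecanedioate
Conditions: Me4NBH(OAc)3 (8 equiv), MeCN/AcOH (1:1), −30 °C
Reagents that add atoms: none
Why: Evans–Saksena directed reduction: each of the C9 and C15 hydroxyls exchanges onto boron and delivers hydride intramolecularly through a chair six-membered transition state to the protonated ketone, setting C7 and C17 1,3-anti; both ends react alike.

Step 8
Reactants: 12 tetraol diester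
Product: 13 C5–C19 diester with PMP acetals across O9/O11 and O13/O15 and free C7 and C17 hydroxyls
Conditions: DDQ (2.3 equiv), 4 Å molecular sieves, CH2Cl2, 0 °C
Reagents that add atoms: none
Why: Oikawa–Yonemitsu oxidative acetalisation: DDQ abstracts hydride from each PMB ether and the benzylic oxocarbenium ion is trapped by the only hydroxyl that can close a six-membered ring (O9 for the C11 ether, O15 for the C13 ether). O9 and O15 are thereby masked and O7 and O17 left free, and water is excluded to prevent over-oxidation to benzoates.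

Step 9
Reactants: 13 bis(PMP acetal) diol diester
Product: 14 mono-reduced triol ester (C5 primary alcohol, C19 methyl ester)
Conditions: LiBH4 (0.6 equiv), THF, 0 °C; recovered 13 is resubmitted
Reagents that add atoms: none
Why: Hydroxyl-assisted borohydride reduction of a β-hydroxy ester; the two esters are homotopic, so either gives the same compound. With substoichiometric hydride the mono-reduced product is the statistical maximum (at most half per pass) and differs strongly in polarity from 13 and from the over-reduced tetraol.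

Step 10
Reactants: 14 triol ester
Product: 15 C5 triethylsilyl ether
Conditions: Et3SiCl (1.05 equiv), imidazole, CH2Cl2, −78 → −40 °C
Reagents that add atoms: chlorotriethylsilane, CC[Si](CC)(CC)Cl
Why: The primary hydroxyl is silylated much faster than the two secondary ones at low temperature; the primary TES ether later serves as a latent aldehyde.

Step 11
Reactants: 15 C5 triethylsilyl ether
Product: 16 C18-methylated β-hydroxy ester (17,18-anti)
Conditions: LiN(iPr)2 (3.3 equiv), THF, −78 → −20 °C; MeI (5 equiv), DMPU, −78 → −20 °C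
Reagents that add atoms: iodomethane, CI
Why: Fráter–Seebach alkylation: the base forms the O7 and O17 alkoxides and the C19 ester enolate, and the lithium chelate between O17 and the enolate oxygen is methylated on the face away from the C16 chain, giving C18 anti to O17. The C5 end has no acidic C–H and the O7 alkoxide is a spectator.

Step 12
Reactants: 16 methylated hydroxy ester
Product: 17 C7,C17-bis(TBS) ether
Conditions: TBSOTf, 2,6-lutidine, CH2Cl2, −78 → 0 °C
Reagents that add atoms: tert-butyldimethylsilyl trifluoromethanesulfonate, CC(C)(C)[Si](C)(C)OS(=O)(=O)C(F)(F)F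
Why: A silyl triflate with a hindered pyridine base silylates both secondary hydroxyls, including the hindered one at C17.

Step 13
Reactants: 17 bis(TBS) ether
Product: 18 C5 aldehyde
Conditions: (COCl)2, DMSO, CH2Cl2, −78 → −40 °C; Et3N, −78 → 0 °C
Reagents that add atoms: none
Why: Under Swern conditions a primary TES ether is converted directly into the aldehyde, because activated DMSO attacks the silyl ether oxygen; secondary TBS ethers, the acetals and the ester are not affected.

Step 14
Reactants: 18 C5 aldehyde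
Product: 19 (Z)-enoate diester (C3 and C19 methyl esters)
Conditions: (CF3CH2O)2P(O)CH(CH3)CO2Me, KN(SiMe3)2, 18-crown-6, THF, −78 °C
Reagents that add atoms: methyl 2-[bis(2,2,2-trifluoroethoxy)phosphoryl]propanoate, COC(=O)C(C)P(=O)(OCC(F)(F)F)OCC(F)(F)F
Why: Still–Gennari olefination: the electron-poor phosphonate with a dissociated potassium counter-ion eliminates fast from the kinetically formed adduct and gives the (Z)-trisubstituted enoate, with C3 and C6 cis across C4=C5.

Step 15
Reactants: 19 (Z)-enoate diester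
Product: 20 C3,C19-diol
Conditions: iBu2AlH (6 equiv), THF, −78 → −30 °C; aq. potassium sodium tartrate
Reagents that add atoms: none
Why: Excess aluminium hydride reduces both esters to primary alcohols; in THF below −30 °C reductive opening of the PMP acetals, which needs a free Lewis acid and higher temperature, should not compete.

Step 16
Reactants: 20 C3,C19-diol
Product: 21 (Z)-enal with free C19 hydroxyl
Conditions: MnO2 (activated, excess), CH2Cl2, rt, short contact time
Reagents that add atoms: none
Why: MnO2 oxidises only the allylic alcohol, so the two primary alcohols are distinguished by their electronic nature and C19 needs no protecting group.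

Step 17
Reactants: 21 (Z)-enal
Product: 22 methyl (2Z,4Z)-dienoate with free C19 hydroxyl
Conditions: (CF3CH2O)2P(O)CH2CO2Me, KN(SiMe3)2, 18-crown-6, THF, −78 °C
Reagents that add atoms: methyl 2-[bis(2,2,2-trifluoroethoxy)phosphoryl]acetate, COC(=O)CP(=O)(OCC(F)(F)F)OCC(F)(F)F
Why: A second Still–Gennari olefination on the (Z)-enal gives the 2Z alkene; the preformed phosphonate anion is too weakly basic to deprotonate the C19 hydroxyl.

Step 18
Reactants: 22 dienoate alcohol
Product: 23 C1–C19 aldehyde (west fragment)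
Conditions: Dess–Martin periodinane, NaHCO3, CH2Cl2, 0 °C → rt
Reagents that add atoms: none
Why: Buffered periodinane oxidation gives the α-methyl aldehyde without epimerisation at C18 or isomerisation of the dienoate.

Step 19
Reactants: 24 8-chlorooctan-1-ol; 5 allyl acetate
Product: 25 (R)-11-chloroundec-1-en-4-ol
Conditions: 5 (2 equiv), [Ir(cod)Cl]2 (2.5 mol%), (S)-Cl,MeO-BIPHEP (5 mol%), 4-chloro-3-nitrobenzoic acid (10 mol%), Cs2CO3 (20 mol%), THF, 100 °C
Reagents that add atoms: none
Why: The same iridium-catalysed allylation from the alcohol oxidation level sets C31 by catalyst control; the primary chloride is inert to the catalytic carbonate and later becomes the phosphonium salt.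

Step 20
Reactants: 25 (R)-11-chloroundec-1-en-4-ol
Product: 26 (R)-tert-butyl[(11-chloroundec-1-en-4-yl)oxy]dimethylsilane
Conditions: TBSCl, imidazole, DMF, rt
Reagents that add atoms: tert-butylchlorodimethylsilane, CC(C)(C)[Si](C)(C)Cl
Why: Standard silylation of a secondary alcohol.

Step 21
Reactants: 26 homoallylic silyl ether
Product: 27 (R)-5-(tert-butyldimethylsilyloxy)-12-chlorododecanal
Conditions: Rh(acac)(CO)2 (1 mol%), BIPHEPHOS (3 mol%), CO/H2 (1:1, 10 bar), THF, 60 °C
Reagents that add atoms: carbon monoxide, [C-]#[O+]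
Why: Rhodium-catalysed hydroformylation; the wide-bite-angle bisphosphite directs formylation to the terminal carbon, adding the one carbon that places the next carbonyl (C27) three methylenes from C31.

Step 22
Reactants: 27 (R)-5-(tert-butyldimethylsilyloxy)-12-chlorododecanal; 5 allyl acetate
Product: 28 (4R,8R)-8-(tert-butyldimethylsilyloxy)-15-chloropentadec-1-en-4-ol
Conditions: 5 (2 equiv), [Ir(cod)Cl]2 (2.5 mol%), (S)-Cl,MeO-BIPHEP (5 mol%), 4-chloro-3-nitrobenzoic acid (10 mol%), Cs2CO3 (20 mol%), iPrOH (2 equiv), THF, 100 °C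
Reagents that add atoms: none
Why: The same allylation from the aldehyde oxidation level, with isopropanol as terminal reductant; C27 is set by the catalyst, and the remote C31 centre exerts no bias.

Step 23
Reactants: 28 homoallylic alcohol
Product: 29 (4R,8R)-4,8-bis(tert-butyldimethylsilyloxy)-15-chloropentadec-1-ene
Conditions: TBSCl, imidazole, DMF, rt
Reagents that add atoms: tert-butylchlorodimethylsilane, CC(C)(C)[Si](C)(C)Cl
Why: Standard silylation.

Step 24
Reactants: 29 bis(silyl ether) alkene
Product: 30 (5R,9R)-5,9-bis(tert-butyldimethylsilyloxy)-16-chlorohexadecanal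
Conditions: Rh(acac)(CO)2 (1 mol%), BIPHEPHOS (3 mol%), CO/H2 (1:1, 10 bar), THF, 60 °C
Reagents that add atoms: carbon monoxide, [C-]#[O+]
Why: Linear hydroformylation as in step 21 gives the C23 aldehyde.

Step 25
Reactants: 30 C23 aldehyde; 5 allyl acetate
Product: 31 19-chloro-8,12-bis(tert-butyldimethylsilyloxy)nonadec-1-en-4-ol (C23, C27 and C31 as in the target)
Conditions: 5 (2 equiv), [Ir(cod)Cl]2 (2.5 mol%), (S)-Cl,MeO-BIPHEP (5 mol%), 4-chloro-3-nitrobenzoic acid (10 mol%), Cs2CO3 (20 mol%), iPrOH (2 equiv), THF, 100 °C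
Reagents that add atoms: none
Why: Third catalyst-controlled allylation, setting C23 in the same sense as C27 and C31.

Step 26
Reactants: 31 homoallylic alcohol
Product: 32 tris(TBS) ether of 31
Conditions: TBSCl, imidazole, DMF, rt
Reagents that add atoms: tert-butylchlorodimethylsilane, CC(C)(C)[Si](C)(C)Cl
Why: Standard silylation.

Step 27
Reactants: 32 tris(TBS) alkene
Product: 33 18-chloro-3,7,11-tris(tert-butyldimethylsilyloxy)octadecanal (C21 aldehyde)
Conditions: O3, CH2Cl2, −78 °C; PPh3, −78 °C → rt
Reagents that add atoms: ozone, [O-][O+]=O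
Why: Ozonolysis with reductive work-up removes the terminal methylene and exposes C21 as a β-silyloxy aldehyde.

Step 28
Reactants: 33 C21 aldehyde
Product: 34 (Z)-alkenyl iodide (C20–C38, C38 chloride)
Conditions: [Ph3PCH2CH3]I, n-BuLi, THF, rt; I2, −78 °C; NaN(SiMe3)2, −20 °C; 33, −78 → −20 °C
Reagents that add atoms: ethyltriphenylphosphonium iodide, CC[P+](c1ccccc1)(c1ccccc1)c1ccccc1.[I-]; iodine, II
Why: Stork–Zhao-type Wittig reaction of the α-iodo ylide Ph3P=C(I)CH3; kinetic oxaphosphetane formation of this non-stabilised ylide gives the (Z)-2-iodoalk-2-ene with iodine cis to C22, which fixes the C20=C21 geometry before the union.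

Step 29
Reactants: 34 (Z)-alkenyl iodide chloride
Product: 36 C20–C38 phosphonium iodide, via primary iodide 35 (not isolated)
Conditions: NaI, PPh3, NaHCO3, MeCN, 80 °C
Reagents that add atoms: sodium iodide, [Na+].[I-]; triphenylphosphine, c1ccc(cc1)P(c1ccccc1)c1ccccc1
Why: Finkelstein exchange in the flask followed by quaternisation of the primary iodide; the alkenyl iodide and silyl ethers are inert to PPh3 without a transition metal.

Step 30
Reactants: 37 (R)-propylene oxide
Product: 38 (R)-hept-6-en-2-ol
Conditions: CH2=CHCH2CH2MgBr, CuI (10 mol%), THF, −30 → 0 °C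
Reagents that add atoms: but-3-enylmagnesium bromide, C=CCC[Mg]Br
Why: Copper-catalysed Grignard opening of the epoxide at its unsubstituted carbon; C49 comes unchanged from the chiral pool.

Step 31
Reactants: 38 (R)-hept-6-en-2-ol
Product: 39 (R)-tert-butyl(hept-6-en-2-yloxy)dimethylsilane
Conditions: TBSCl, imidazole, DMF, rt
Reagents that add atoms: tert-butylchlorodimethylsilane, CC(C)(C)[Si](C)(C)Cl
Why: Standard silylation.

Step 32
Reactants: 39 silyl ether alkene
Product: 40 (R)-7-(tert-butyldimethylsilyloxy)octanal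
Conditions: Rh(acac)(CO)2 (1 mol%), BIPHEPHOS (3 mol%), CO/H2 (1:1, 10 bar), THF, 60 °C
Reagents that add atoms: carbon monoxide, [C-]#[O+]
Why: Linear hydroformylation of the terminal alkene gives the C43 aldehyde in one step.

Step 33
Reactants: 40 (R)-7-(tert-butyldimethylsilyloxy)octanal; 41 (S)-4-benzyl-3-propanoyl-1,3-oxazolidin-2-one
Product: 42 (S)-4-benzyl-3-[(2S,3R,9R)-9-(tert-butyldimethylsilyloxy)-3-hydroxy-2-methyldecanoyl]-1,3-oxazolidin-2-one
Conditions: Bu2BOTf, iPr2NEt, CH2Cl2, −78 → 0 °C; 40, −78 → 0 °C; pH 7 buffer, MeOH, H2O2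
Reagents that add atoms: none
Why: Evans syn-aldol: the (Z)-boron enolate reacts through a Zimmerman–Traxler chair with the auxiliary carbonyl dipole opposed to the enolate, which gives the 2S,3R syn adduct and so sets C42 and C43.

Step 34
Reactants: 42 aldol adduct
Product: 43 C43 TBS ether of 42
Conditions: TBSOTf, 2,6-lutidine, CH2Cl2, −78 → 0 °C
Reagents that add atoms: tert-butyldimethylsilyl trifluoromethanesulfonate, CC(C)(C)[Si](C)(C)OS(=O)(=O)C(F)(F)F
Why: Silylation of the β-hydroxy imide under non-basic conditions avoids retro-aldol cleavage.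

Step 35
Reactants: 43 silylated aldol adduct
Product: 44 (2R,3R,9R)-3,9-bis(tert-butyldimethylsilyloxy)-2-methyldecan-1-ol
Conditions: LiBH4, MeOH (1 equiv), THF, 0 °C
Reagents that add atoms: none
Why: Reductive removal of the auxiliary by borohydride attack at the exocyclic carbonyl gives the primary alcohol without touching C42.

Step 36
Reactants: 44 primary alcohol; 5 allyl acetate
Product: 45 homoallylic alcohol (C38–C50; O41, C42-methyl and O43 syn,syn)
Conditions: 5 (2 equiv), [Ir(cod)Cl]2 (2.5 mol%), (S)-Cl,MeO-BIPHEP (5 mol%), 4-chloro-3-nitrobenzoic acid (10 mol%), Cs2CO3 (20 mol%), THF, 100 °C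
Reagents that add atoms: none
Why: Allylation from the alcohol oxidation level: the α-stereogenic aldehyde is only a transient, so C42 should not epimerise. The same ligand antipode sets C41 syn to the C42 methyl, the Felkin sense, so catalyst and substrate preferences agree.

Step 37
Reactants: 45 homoallylic alcohol
Product: 46 C41 triethylsilyl ether
Conditions: Et3SiOTf, 2,6-lutidine, CH2Cl2, −78 °C
Reagents that add atoms: triethylsilyl trifluoromethanesulfonate, CC[Si](CC)(CC)OS(=O)(=O)C(F)(F)F
Why: The hindered secondary hydroxyl is silylated with the triflate; the more labile TES group marks O41 as the future lactone oxygen among TBS ethers.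

Step 38
Reactants: 46 TES ether alkene
Product: 47 C39 aldehyde (fragment C39–C50)
Conditions: O3, CH2Cl2, −78 °C; PPh3, −78 °C → rt
Reagents that add atoms: ozone, [O-][O+]=O
Why: Ozonolysis removes the terminal methylene and leaves the C39 aldehyde for the Wittig union.

Step 39
Reactants: 36 C20–C38 phosphonium iodide; 47 C39 aldehyde
Product: 49 C20–C50 (Z)-alkenyl iodide (east fragment), via phosphonium ylide 48 (not isolated)
Conditions: NaN(SiMe3)2 (0.98 equiv), THF, −78 → 0 °C; 47, −78 °C → rt
Reagents that add atoms: none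
Why: Wittig reaction of a non-stabilised ylide under lithium-free conditions gives the Z alkene by kinetic formation of the cis-oxaphosphetane. The amide base is consumed by the phosphonium salt before the aldehyde is added, so neither the alkenyl iodide nor the β-silyloxy aldehyde meets free base.

Step 40
Reactants: 49 C20–C50 alkenyl iodide; 23 C1–C19 aldehyde
Product: 50 C19 allylic alcohol (complete C1–C50 chain)
Conditions: CrCl2 (10 equiv), NiCl2 (1 mol%), THF/DMF (1:3), rt
Reagents that add atoms: none
Why: Nozaki–Hiyama–Kishi coupling: nickel inserts into the C–I bond with retention of alkene geometry and hands the alkenyl group to trivalent chromium, which adds to the aldehyde and ignores the ester. C19 is set by Felkin–Anh attack anti to the C17-bearing substituent, the sense that is also 1,3-anti to O17 in this 2,3-anti aldehyde, so both substrate biases point to the 19S carbinol.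

Step 41
Reactants: 50 C19 allylic alcohol
Product: 51 C19 TBS ether
Conditions: TBSOTf, 2,6-lutidine, CH2Cl2, −78 → 0 °C
Reagents that add atoms: tert-butyldimethylsilyl trifluoromethanesulfonate, CC(C)(C)[Si](C)(C)OS(=O)(=O)C(F)(F)F
Why: Silylation of the hindered allylic hydroxyl under non-acidic conditions avoids allylic ionisation and leaves the TES ether in place.

Step 42
Reactants: 51 fully silylated chain
Product: 52 C41 alcohol
Conditions: HF·pyridine, pyridine, THF, 0 °C
Reagents that add atoms: none
Why: Buffered HF·pyridine cleaves the single TES ether much faster than secondary TBS ethers and does not hydrolyse the acetals, so only O41 is exposed.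

Step 43
Reactants: 52 C41 alcohol methyl ester
Product: 53 seco acid
Conditions: LiOH, THF/MeOH/H2O, 0 °C → rt; pH 4 phosphate buffer
Reagents that add atoms: lithium hydroxide, [Li+].[OH-]
Why: Saponification of the unhindered methyl ester; hydroxide attacks the acyl carbon and not C3, so the 2Z geometry should be retained, and the buffered work-up spares the acetals.

Step 44
Reactants: 53 seco acid
Product: 55 fully protected macrolactone, via mixed anhydride 54 (not isolated)
Conditions: 2-methyl-6-nitrobenzoic anhydride (1.3 equiv), DMAP (0.2 equiv), Et3N (3 equiv), CH2Cl2, rt, slow addition of 53 to a final concentration near 1 mM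
Reagents that add atoms: none
Why: Shiina macrolactonisation: the carboxylate forms a mixed anhydride with the hindered aromatic anhydride, and acyl transfer through the acylpyridinium ion to the single free hydroxyl closes the 42-membered ring under high dilution. Room temperature and a low loading of the nucleophilic catalyst limit the conjugate addition–elimination at C3 that would isomerise the dienoate.

Step 45
Reactants: 55 fully protected macrolactone
Product: 56 target macrolide CNP0392687.2
Conditions: 48% aq. HF, MeCN/THF, 0 °C → rt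
Reagents that add atoms: none
Why: Aqueous HF cleaves the eight TBS ethers and hydrolyses both PMP acetals in one operation; the conditions are mild enough for the lactone, the dienoate and the allylic C19 carbinol.

## Compound list

1 | methyl acetoacetate | COC(=O)CC(C)=O | starting material
2 | methyl 3-(trimethylsilyloxy)but-2-enoate | COC(=O)C=C(C)O[Si](C)(C)C | intermediate
3 | 1-methoxy-1,3-bis(trimethylsilyloxy)buta-1,3-diene | COC(O[Si](C)(C)C)=CC(=C)O[Si](C)(C)C | intermediate
4 | propane-1,3-diol | OCCCO | starting material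
5 | allyl acetate | CC(=O)OCC=C | starting material
6 | (S)-hex-5-ene-1,3-diol (not isolated) | C=CC[C@H](O)CCO | intermediate
7 | (4S,6S)-nona-1,8-diene-4,6-diol | C=CC[C@H](O)C[C@@H](O)CC=C | intermediate
8 | (4S,6S)-4,6-bis(4-methoxybenzyloxy)nona-1,8-diene | C=CC[C@H](OCc1ccc(OC)cc1)C[C@@H](OCc1ccc(OC)cc1)CC=C | intermediate
9 | (3R,5R)-3,5-bis(4-methoxybenzyloxy)heptanedial (C9–C15 dialdehyde) | O=CC[C@H](OCc1ccc(OC)cc1)C[C@@H](OCc1ccc(OC)cc1)CC=O | intermediate
10 | mono-aldol aldehyde, as its difluoroboron aldolate and silyl enol ether (not isolated) | COC(=O)C=C(C[C@@H](OB(F)F)C[C@H](OCc1ccc(OC)cc1)C[C@@H](OCc1ccc(OC)cc1)CC=O)O[Si](C)(C)C | intermediate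
11 | dimethyl (5S,7S,9S,11S)-5,11-dihydroxy-7,9-bis(4-methoxybenzyloxy)-3,13-dioxopentadecanedioate (C5–C19) | COC(=O)CC(=O)C[C@@H](O)C[C@H](OCc1ccc(OC)cc1)C[C@@H](OCc1ccc(OC)cc1)C[C@H](O)CC(=O)CC(=O)OC | intermediate
12 | dimethyl (3R,5R,7S,9S,11R,13R)-3,5,11,13-tetrahydroxy-7,9-bis(4-methoxybenzyloxy)pentadecanedioate | COC(=O)C[C@H](O)C[C@@H](O)C[C@H](OCc1ccc(OC)cc1)C[C@@H](OCc1ccc(OC)cc1)C[C@H](O)C[C@@H](O)CC(=O)OC | intermediate
13 | C5–C19 dimethyl diester, O9/O11 and O13/O15 as 4-methoxybenzylidene acetals, free C7 and C17 hydroxyls | COC(=O)C[C@H](O)C[C@@H]1C[C@H](OC(c2ccc(OC)cc2)O1)C[C@@H]1C[C@H](OC(c2ccc(OC)cc2)O1)C[C@@H](O)CC(=O)OC | intermediate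
14 | mono-reduced triol ester (C5 CH2OH, C19 CO2Me) | OCC[C@H](O)C[C@@H]1C[C@H](OC(c2ccc(OC)cc2)O1)C[C@@H]1C[C@H](OC(c2ccc(OC)cc2)O1)C[C@@H](O)CC(=O)OC | intermediate
15 | C5 triethylsilyl ether of 14 | CC[Si](CC)(CC)OCC[C@H](O)C[C@@H]1C[C@H](OC(c2ccc(OC)cc2)O1)C[C@@H]1C[C@H](OC(c2ccc(OC)cc2)O1)C[C@@H](O)CC(=O)OC | intermediate
16 | C18-methylated hydroxy ester (17,18-anti) | CC[Si](CC)(CC)OCC[C@H](O)C[C@@H]1C[C@H](OC(c2ccc(OC)cc2)O1)C[C@@H]1C[C@H](OC(c2ccc(OC)cc2)O1)C[C@@H](O)[C@@H](C)C(=O)OC | intermediate
17 | C7,C17-bis(TBS) ether of 16 | CC[Si](CC)(CC)OCC[C@H](O[Si](C)(C)C(C)(C)C)C[C@@H]1C[C@H](OC(c2ccc(OC)cc2)O1)C[C@@H]1C[C@H](OC(c2ccc(OC)cc2)O1)C[C@@H](O[Si](C)(C)C(C)(C)C)[C@@H](C)C(=O)OC | intermediate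
18 | C5 aldehyde | O=CC[C@H](O[Si](C)(C)C(C)(C)C)C[C@@H]1C[C@H](OC(c2ccc(OC)cc2)O1)C[C@@H]1C[C@H](OC(c2ccc(OC)cc2)O1)C[C@@H](O[Si](C)(C)C(C)(C)C)[C@@H](C)C(=O)OC | intermediate
19 | (Z)-enoate diester (C3–C19) | COC(=O)/C(C)=C\C[C@H](O[Si](C)(C)C(C)(C)C)C[C@@H]1C[C@H](OC(c2ccc(OC)cc2)O1)C[C@@H]1C[C@H](OC(c2ccc(OC)cc2)O1)C[C@@H](O[Si](C)(C)C(C)(C)C)[C@@H](C)C(=O)OC | intermediate
20 | C3,C19-diol with (Z)-C4=C5 | OC/C(C)=C\C[C@H](O[Si](C)(C)C(C)(C)C)C[C@@H]1C[C@H](OC(c2ccc(OC)cc2)O1)C[C@@H]1C[C@H](OC(c2ccc(OC)cc2)O1)C[C@@H](O[Si](C)(C)C(C)(C)C)[C@@H](C)CO | intermediate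
21 | (Z)-enal with free C19 hydroxyl | O=C/C(C)=C\C[C@H](O[Si](C)(C)C(C)(C)C)C[C@@H]1C[C@H](OC(c2ccc(OC)cc2)O1)C[C@@H]1C[C@H](OC(c2ccc(OC)cc2)O1)C[C@@H](O[Si](C)(C)C(C)(C)C)[C@@H](C)CO | intermediate
22 | methyl (2Z,4Z)-dienoate with free C19 hydroxyl | COC(=O)/C=C\C(C)=C/C[C@H](O[Si](C)(C)C(C)(C)C)C[C@@H]1C[C@H](OC(c2ccc(OC)cc2)O1)C[C@@H]1C[C@H](OC(c2ccc(OC)cc2)O1)C[C@@H](O[Si](C)(C)C(C)(C)C)[C@@H](C)CO | intermediate
23 | C1–C19 aldehyde (west fragment) | COC(=O)/C=C\C(C)=C/C[C@H](O[Si](C)(C)C(C)(C)C)C[C@@H]1C[C@H](OC(c2ccc(OC)cc2)O1)C[C@@H]1C[C@H](OC(c2ccc(OC)cc2)O1)C[C@@H](O[Si](C)(C)C(C)(C)C)[C@@H](C)C=O | intermediate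
24 | 8-chlorooctan-1-ol | OCCCCCCCCCl | starting material
25 | (R)-11-chloroundec-1-en-4-ol | C=CC[C@H](O)CCCCCCCCl | intermediate
26 | (R)-tert-butyl[(11-chloroundec-1-en-4-yl)oxy]dimethylsilane | C=CC[C@H](O[Si](C)(C)C(C)(C)C)CCCCCCCCl | intermediate
27 | (R)-5-(tert-butyldimethylsilyloxy)-12-chlorododecanal | O=CCCC[C@H](O[Si](C)(C)C(C)(C)C)CCCCCCCCl | intermediate
28 | (4R,8R)-8-(tert-butyldimethylsilyloxy)-15-chloropentadec-1-en-4-ol | C=CC[C@H](O)CCC[C@H](O[Si](C)(C)C(C)(C)C)CCCCCCCCl | intermediate
29 | (4R,8R)-4,8-bis(tert-butyldimethylsilyloxy)-15-chloropentadec-1-ene | C=CC[C@H](O[Si](C)(C)C(C)(C)C)CCC[C@H](O[Si](C)(C)C(C)(C)C)CCCCCCCCl | intermediate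
30 | (5R,9R)-5,9-bis(tert-butyldimethylsilyloxy)-16-chlorohexadecanal | O=CCCC[C@H](O[Si](C)(C)C(C)(C)C)CCC[C@H](O[Si](C)(C)C(C)(C)C)CCCCCCCCl | intermediate
31 | 19-chloro-8,12-bis(tert-butyldimethylsilyloxy)nonadec-1-en-4-ol (C23, C27, C31 as in the target) | C=CC[C@H](O)CCC[C@H](O[Si](C)(C)C(C)(C)C)CCC[C@H](O[Si](C)(C)C(C)(C)C)CCCCCCCCl | intermediate
32 | tris(TBS) ether of 31 | C=CC[C@H](O[Si](C)(C)C(C)(C)C)CCC[C@H](O[Si](C)(C)C(C)(C)C)CCC[C@H](O[Si](C)(C)C(C)(C)C)CCCCCCCCl | intermediate
33 | 18-chloro-3,7,11-tris(tert-butyldimethylsilyloxy)octadecanal (C21 aldehyde) | O=CC[C@H](O[Si](C)(C)C(C)(C)C)CCC[C@H](O[Si](C)(C)C(C)(C)C)CCC[C@H](O[Si](C)(C)C(C)(C)C)CCCCCCCCl | intermediate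
34 | (Z)-alkenyl iodide, C20–C38 with C38 chloride | C/C(I)=C/C[C@H](O[Si](C)(C)C(C)(C)C)CCC[C@H](O[Si](C)(C)C(C)(C)C)CCC[C@H](O[Si](C)(C)C(C)(C)C)CCCCCCCCl | intermediate
35 | primary iodide corresponding to 34 (not isolated) | C/C(I)=C/C[C@H](O[Si](C)(C)C(C)(C)C)CCC[C@H](O[Si](C)(C)C(C)(C)C)CCC[C@H](O[Si](C)(C)C(C)(C)C)CCCCCCCI | intermediate
36 | C20–C38 triphenylphosphonium iodide | C/C(I)=C/C[C@H](O[Si](C)(C)C(C)(C)C)CCC[C@H](O[Si](C)(C)C(C)(C)C)CCC[C@H](O[Si](C)(C)C(C)(C)C)CCCCCCC[P+](c1ccccc1)(c1ccccc1)c1ccccc1.[I-] | intermediate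
37 | (R)-propylene oxide | C[C@@H]1CO1 | starting material
38 | (R)-hept-6-en-2-ol | C=CCCC[C@@H](C)O | intermediate
39 | (R)-tert-butyl(hept-6-en-2-yloxy)dimethylsilane | C=CCCC[C@@H](C)O[Si](C)(C)C(C)(C)C | intermediate
40 | (R)-7-(tert-butyldimethylsilyloxy)octanal | O=CCCCCC[C@@H](C)O[Si](C)(C)C(C)(C)C | intermediate
41 | (S)-4-benzyl-3-propanoyl-1,3-oxazolidin-2-one | CCC(=O)N1[C@@H](Cc2ccccc2)COC1=O | starting material
42 | (S)-4-benzyl-3-[(2S,3R,9R)-9-(tert-butyldimethylsilyloxy)-3-hydroxy-2-methyldecanoyl]-1,3-oxazolidin-2-one | O=C1OC[C@H](Cc2ccccc2)N1C(=O)[C@@H](C)[C@H](O)CCCCC[C@@H](C)O[Si](C)(C)C(C)(C)C | intermediate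
43 | (S)-4-benzyl-3-[(2S,3R,9R)-3,9-bis(tert-butyldimethylsilyloxy)-2-methyldecanoyl]-1,3-oxazolidin-2-one | O=C1OC[C@H](Cc2ccccc2)N1C(=O)[C@@H](C)[C@H](O[Si](C)(C)C(C)(C)C)CCCCC[C@@H](C)O[Si](C)(C)C(C)(C)C | intermediate
44 | (2R,3R,9R)-3,9-bis(tert-butyldimethylsilyloxy)-2-methyldecan-1-ol | OC[C@@H](C)[C@H](O[Si](C)(C)C(C)(C)C)CCCCC[C@@H](C)O[Si](C)(C)C(C)(C)C | intermediate
45 | 6,12-bis(tert-butyldimethylsilyloxy)-5-methyltridec-1-en-4-ol (O41, C42-methyl, O43 syn,syn; C49 R) | C=CC[C@H](O)[C@@H](C)[C@H](O[Si](C)(C)C(C)(C)C)CCCCC[C@@H](C)O[Si](C)(C)C(C)(C)C | intermediate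
46 | C41 triethylsilyl ether of 45 | C=CC[C@H](O[Si](CC)(CC)CC)[C@@H](C)[C@H](O[Si](C)(C)C(C)(C)C)CCCCC[C@@H](C)O[Si](C)(C)C(C)(C)C | intermediate
47 | 5,11-bis(tert-butyldimethylsilyloxy)-4-methyl-3-(triethylsilyloxy)dodecanal (C39 aldehyde) | O=CC[C@H](O[Si](CC)(CC)CC)[C@@H](C)[C@H](O[Si](C)(C)C(C)(C)C)CCCCC[C@@H](C)O[Si](C)(C)C(C)(C)C | intermediate
48 | phosphonium ylide from 36 (not isolated) | C/C(I)=C/C[C@H](O[Si](C)(C)C(C)(C)C)CCC[C@H](O[Si](C)(C)C(C)(C)C)CCC[C@H](O[Si](C)(C)C(C)(C)C)CCCCCCC=P(c1ccccc1)(c1ccccc1)c1ccccc1 | intermediate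
49 | C20–C50 (20Z,38Z)-alkenyl iodide (east fragment) | C/C(I)=C/C[C@H](O[Si](C)(C)C(C)(C)C)CCC[C@H](O[Si](C)(C)C(C)(C)C)CCC[C@H](O[Si](C)(C)C(C)(C)C)CCCCCC/C=C\C[C@H](O[Si](CC)(CC)CC)[C@@H](C)[C@H](O[Si](C)(C)C(C)(C)C)CCCCC[C@@H](C)O[Si](C)(C)C(C)(C)C | intermediate
50 | C19 allylic alcohol, complete C1–C50 chain | COC(=O)/C=C\C(C)=C/C[C@H](O[Si](C)(C)C(C)(C)C)C[C@@H]1C[C@H](OC(c2ccc(OC)cc2)O1)C[C@@H]1C[C@H](OC(c2ccc(OC)cc2)O1)C[C@@H](O[Si](C)(C)C(C)(C)C)[C@@H](C)[C@H](O)/C(C)=C\C[C@H](O[Si](C)(C)C(C)(C)C)CCC[C@H](O[Si](C)(C)C(C)(C)C)CCC[C@H](O[Si](C)(C)C(C)(C)C)CCCCCC/C=C\C[C@H](O[Si](CC)(CC)CC)[C@@H](C)[C@H](O[Si](C)(C)C(C)(C)C)CCCCC[C@@H](C)O[Si](C)(C)C(C)(C)C | intermediate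
51 | C19 TBS ether of 50 | COC(=O)/C=C\C(C)=C/C[C@H](O[Si](C)(C)C(C)(C)C)C[C@@H]1C[C@H](OC(c2ccc(OC)cc2)O1)C[C@@H]1C[C@H](OC(c2ccc(OC)cc2)O1)C[C@@H](O[Si](C)(C)C(C)(C)C)[C@@H](C)[C@H](O[Si](C)(C)C(C)(C)C)/C(C)=C\C[C@H](O[Si](C)(C)C(C)(C)C)CCC[C@H](O[Si](C)(C)C(C)(C)C)CCC[C@H](O[Si](C)(C)C(C)(C)C)CCCCCC/C=C\C[C@H](O[Si](CC)(CC)CC)[C@@H](C)[C@H](O[Si](C)(C)C(C)(C)C)CCCCC[C@@H](C)O[Si](C)(C)C(C)(C)C | intermediate
52 | C41 alcohol methyl ester | COC(=O)/C=C\C(C)=C/C[C@H](O[Si](C)(C)C(C)(C)C)C[C@@H]1C[C@H](OC(c2ccc(OC)cc2)O1)C[C@@H]1C[C@H](OC(c2ccc(OC)cc2)O1)C[C@@H](O[Si](C)(C)C(C)(C)C)[C@@H](C)[C@H](O[Si](C)(C)C(C)(C)C)/C(C)=C\C[C@H](O[Si](C)(C)C(C)(C)C)CCC[C@H](O[Si](C)(C)C(C)(C)C)CCC[C@H](O[Si](C)(C)C(C)(C)C)CCCCCC/C=C\C[C@H](O)[C@@H](C)[C@H](O[Si](C)(C)C(C)(C)C)CCCCC[C@@H](C)O[Si](C)(C)C(C)(C)C | intermediate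
53 | seco acid | OC(=O)/C=C\C(C)=C/C[C@H](O[Si](C)(C)C(C)(C)C)C[C@@H]1C[C@H](OC(c2ccc(OC)cc2)O1)C[C@@H]1C[C@H](OC(c2ccc(OC)cc2)O1)C[C@@H](O[Si](C)(C)C(C)(C)C)[C@@H](C)[C@H](O[Si](C)(C)C(C)(C)C)/C(C)=C\C[C@H](O[Si](C)(C)C(C)(C)C)CCC[C@H](O[Si](C)(C)C(C)(C)C)CCC[C@H](O[Si](C)(C)C(C)(C)C)CCCCCC/C=C\C[C@H](O)[C@@H](C)[C@H](O[Si](C)(C)C(C)(C)C)CCCCC[C@@H](C)O[Si](C)(C)C(C)(C)C | intermediate
54 | mixed anhydride of 53 with 2-methyl-6-nitrobenzoic acid (not isolated) | Cc1cccc([N+](=O)[O-])c1C(=O)OC(=O)/C=C\C(C)=C/C[C@H](O[Si](C)(C)C(C)(C)C)C[C@@H]1C[C@H](OC(c2ccc(OC)cc2)O1)C[C@@H]1C[C@H](OC(c2ccc(OC)cc2)O1)C[C@@H](O[Si](C)(C)C(C)(C)C)[C@@H](C)[C@H](O[Si](C)(C)C(C)(C)C)/C(C)=C\C[C@H](O[Si](C)(C)C(C)(C)C)CCC[C@H](O[Si](C)(C)C(C)(C)C)CCC[C@H](O[Si](C)(C)C(C)(C)C)CCCCCC/C=C\C[C@H](O)[C@@H](C)[C@H](O[Si](C)(C)C(C)(C)C)CCCCC[C@@H](C)O[Si](C)(C)C(C)(C)C | intermediate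
55 | fully protected 42-membered macrolactone | CC1=C/C[C@H](O[Si](C)(C)C(C)(C)C)C[C@@H]2C[C@H](OC(c3ccc(OC)cc3)O2)C[C@@H]2C[C@H](OC(c3ccc(OC)cc3)O2)C[C@@H](O[Si](C)(C)C(C)(C)C)[C@@H](C)[C@H](O[Si](C)(C)C(C)(C)C)/C(C)=C\C[C@H](O[Si](C)(C)C(C)(C)C)CCC[C@H](O[Si](C)(C)C(C)(C)C)CCC[C@H](O[Si](C)(C)C(C)(C)C)CCCCCC/C=C\C[C@@H]([C@@H](C)[C@H](O[Si](C)(C)C(C)(C)C)CCCCC[C@@H](C)O[Si](C)(C)C(C)(C)C)OC(=O)/C=C\1 | intermediate
56 | CNP0392687.2 | CC1=C/C[C@H](O)C[C@@H](O)C[C@H](O)C[C@@H](O)C[C@H](O)C[C@@H](O)[C@@H](C)[C@H](O)/C(C)=C\C[C@H](O)CCC[C@H](O)CCC[C@H](O)CCCCCC/C=C\C[C@@H]([C@@H](C)[C@H](O)CCCCC[C@@H](C)O)OC(=O)/C=C\1 | target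

## Step count and least certain steps

Total step count: 45. Longest linear sequence: 22 steps (steps 3–18 and 40–45, from propane-1,3-diol).

**Step 6 (key step).** The most likely failure is incomplete 1,3-anti face selection at one of the two aldehydes; because both additions must go the right way, any leak is compounded. Loss of a PMB ether by β-elimination from the activated aldehyde, or a stalled second addition, would also lower the throughput. Fallback: setting out from 9, both aldehydes undergo a Ti(OiPr)4/BINOL-catalysed aldol addition of 2,2-dimethyl-6-methylene-4-(trimethylsilyloxy)-1,3-dioxine, using the BINOL antipode whose facial preference coincides with the 1,3-anti bias, so that catalyst and substrate control reinforce each other. This gives the bis(dioxinone) diol F1. Treatment of bis(dioxinone) diol F1 with K2CO3 in methanol opens both dioxinones to the methyl β-keto esters and returns to the route at 11.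

**Step 9.** The reduction cannot distinguish the first ester from the second, so over-reduction and repeated recycling may erode the material balance. Fallback: setting out from 13, controlled monohydrolysis (1 equiv NaOH, THF/H2O, 0 °C), in which the carboxylate formed slows the second hydrolysis, gives the mono-acid F2. Reduction of mono-acid F2 with BH3·SMe2 in THF at 0 °C, which reduces the acid and not the ester, returns to the route at 14.

**Step 11.** Enolisation of a species that already carries two lithium alkoxides may be sluggish through aggregation, the TES group may migrate from O5 to the neighbouring O7 alkoxide, and some O-methylation is possible. Fallback: setting out from 14, tBu2Si(OTf)2 and 2,6-lutidine tie O5 and O7 into the six-membered silylene F3, which leaves O17 as the only free hydroxyl. The ordinary dianion alkylation (2.2 equiv LiN(iPr)2, then MeI) on silylene F3 gives the methylated silylene F4. HF·pyridine removes the silylene from methylated silylene F4 to give the triol ester F5. Selective silylation of the primary hydroxyl of triol ester F5 with Et3SiCl returns to the route at 16.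

**Step 40.** Facial discrimination at C19 may be insufficient, and insertion into the hindered trisubstituted alkenyl iodide may be slow enough for aldehyde 23 to degrade. Fallback: setting out from 50 obtained as a mixture of C19 epimers, Dess–Martin oxidation gives the enone F6. Reagent-controlled reduction of enone F6 with the chiral methyl oxazaborolidine catalyst (enantiomer chosen for the drawn C19 configuration) and catecholborane, the trisubstituted alkenyl group acting as the large substituent, returns to the route at 50 as the single 19S epimer.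

**Step 44.** Reversible conjugate addition of the nucleophilic catalyst to the activated dienoyl intermediate may isomerise C2=C3 from Z to E, and intermolecular acylation may give oligomers. Fallback: setting out from 53, addition of the acid to ethoxyacetylene with catalytic [RuCl2(p-cymene)]2 gives the isolable 1-ethoxyvinyl ester F7. Slow addition of 1-ethoxyvinyl ester F7 to catalytic camphorsulfonic acid in dry 1,2-dichloroethane transfers the acyl group to O41 with loss of ethyl acetate and returns to the route at 55; no nucleophilic base is present at any stage.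

## Further compounds

F1 | step 6 | bis(dioxinone) diol: 6,6'-[(2S,4S,6S,8S)-2,8-dihydroxy-4,6-bis(4-methoxybenzyloxy)nonane-1,9-diyl]bis(2,2-dimethyl-4H-1,3-dioxin-4-one) | CC1(C)OC(=CC(=O)O1)C[C@@H](O)C[C@H](OCc1ccc(OC)cc1)C[C@@H](OCc1ccc(OC)cc1)C[C@H](O)CC1=CC(=O)OC(C)(C)O1
F2 | step 9 | mono-acid of 13 (C5 carboxylic acid, C19 methyl ester) | OC(=O)C[C@H](O)C[C@@H]1C[C@H](OC(c2ccc(OC)cc2)O1)C[C@@H]1C[C@H](OC(c2ccc(OC)cc2)O1)C[C@@H](O)CC(=O)OC
F3 | step 11 | O5,O7-di-tert-butylsilylene of 14 | CC(C)(C)[Si]1(OCC[C@H](O1)C[C@@H]2C[C@H](OC(c3ccc(OC)cc3)O2)C[C@@H]2C[C@H](OC(c3ccc(OC)cc3)O2)C[C@@H](O)CC(=O)OC)C(C)(C)C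
F4 | step 11 | C18-methylated silylene (17,18-anti) | CC(C)(C)[Si]1(OCC[C@H](O1)C[C@@H]2C[C@H](OC(c3ccc(OC)cc3)O2)C[C@@H]2C[C@H](OC(c3ccc(OC)cc3)O2)C[C@@H](O)[C@@H](C)C(=O)OC)C(C)(C)C
F5 | step 11 | C18-methylated triol ester | OCC[C@H](O)C[C@@H]1C[C@H](OC(c2ccc(OC)cc2)O1)C[C@@H]1C[C@H](OC(c2ccc(OC)cc2)O1)C[C@@H](O)[C@@H](C)C(=O)OC
F6 | step 40 | C19 enone of the C1–C50 chain | COC(=O)/C=C\C(C)=C/C[C@H](O[Si](C)(C)C(C)(C)C)C[C@@H]1C[C@H](OC(c2ccc(OC)cc2)O1)C[C@@H]1C[C@H](OC(c2ccc(OC)cc2)O1)C[C@@H](O[Si](C)(C)C(C)(C)C)[C@@H](C)C(=O)/C(C)=C\C[C@H](O[Si](C)(C)C(C)(C)C)CCC[C@H](O[Si](C)(C)C(C)(C)C)CCC[C@H](O[Si](C)(C)C(C)(C)C)CCCCCC/C=C\C[C@H](O[Si](CC)(CC)CC)[C@@H](C)[C@H](O[Si](C)(C)C(C)(C)C)CCCCC[C@@H](C)O[Si](C)(C)C(C)(C)C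
F7 | step 44 | 1-ethoxyvinyl ester of seco acid 53 | C=C(OCC)OC(=O)/C=C\C(C)=C/C[C@H](O[Si](C)(C)C(C)(C)C)C[C@@H]1C[C@H](OC(c2ccc(OC)cc2)O1)C[C@@H]1C[C@H](OC(c2ccc(OC)cc2)O1)C[C@@H](O[Si](C)(C)C(C)(C)C)[C@@H](C)[C@H](O[Si](C)(C)C(C)(C)C)/C(C)=C\C[C@H](O[Si](C)(C)C(C)(C)C)CCC[C@H](O[Si](C)(C)C(C)(C)C)CCC[C@H](O[Si](C)(C)C(C)(C)C)CCCCCC/C=C\C[C@H](O)[C@@H](C)[C@H](O[Si](C)(C)C(C)(C)C)CCCCC[C@@H](C)O[Si](C)(C)C(C)(C)C
A1 | alternative 1 | fully protected macrolide with the (2Z,4Z)-dienoate closed at C3–C4 | CC1=C/C[C@H]2C[C@@H](OC(C)(C)O2)C[C@H]3C[C@@H](OC(C)(C)O3)C[C@H]4C[C@@H](OC(C)(C)O4)[C@@H](C)[C@H](O[Si](C)(C)C(C)(C)C)/C(C)=C\C[C@H](O[Si](C)(C)C(C)(C)C)CCC[C@H](O[Si](C)(C)C(C)(C)C)CCC[C@H](O[Si](C)(C)C(C)(C)C)CCCCCC/C=C\C[C@@H]([C@@H](C)[C@H](O[Si](C)(C)C(C)(C)C)CCCCC[C@@H](C)O[Si](C)(C)C(C)(C)C)OC(=O)/C=C\1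
A2 | alternative 2 | eight-membered diisopropylsilylene acetal holding the C20=C21 Z alkene, C5–C38 chain | COc1ccc(COCC[C@H]2C[C@@H](OC(C)(C)O2)C[C@H]3C[C@@H](OC(C)(C)O3)C[C@H]4C[C@@H](OC(C)(C)O4)[C@@H](C)[C@H](O[Si](C(C)C)(C(C)C)O5)/C(C)=C\C[C@H]5CCC[C@H](O[Si](C)(C)C(C)(C)C)CCC[C@H](O[Si](C)(C)C(C)(C)C)CCCCCCCOC(=O)C(C)(C)C)cc1
A3 | alternative 3 | protected 42-membered cycloalkyne with the C38≡C39 triple bond | CC1=C/C[C@H]2C[C@@H](OC(C)(C)O2)C[C@H]3C[C@@H](OC(C)(C)O3)C[C@H]4C[C@@H](OC(C)(C)O4)[C@@H](C)[C@H](O[Si](C)(C)C(C)(C)C)/C(C)=C\C[C@H](O[Si](C)(C)C(C)(C)C)CCC[C@H](O[Si](C)(C)C(C)(C)C)CCC[C@H](O[Si](C)(C)C(C)(C)C)CCCCCCC#CC[C@@H]([C@@H](C)[C@H](O[Si](C)(C)C(C)(C)C)CCCCC[C@@H](C)O[Si](C)(C)C(C)(C)C)OC(=O)/C=C\1
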